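**How slow.** Ask first how slow this chemistry really is, and take the north-east run as the gauge: there Z goes into chains as Q once G is charged, and its readings show how far and how fast.

| flask | Z | G | temperature | remark | time |
|---|---|---|---|---|---|
| north-east | 1.1 M | 19 mM | 40 °C | run made earlier |  |
| cedar | 1.0 M | 19 mM | 40 °C |  | 20 h |
| ash | 1.0 M | 60 mM | 0 °C |  | 20 h |
| alder | 0.30 M | 19 mM | 80 °C |  | 20 h |
| maple | 0.60 M | 40 mM | 0 °C |  | 20 h |
| birch | 3.0 M | 19 mM | 40 °C |  | 20 h |

- north-east (time / h: Q / %, Z / %): 1.50: 81.1, 19.0; 4.00: 93.8, 6.2; 8.00: 93.8, 6.4; 12.0: 93.3, 6.6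

(scatter of a reading: 0.3 percentage points)

- the flasks by amount of Q, in percent of the Z charged, highest first, at 20 h (cedar / ash / alder / maple / birch)
- the same order at 4.0 h (cedar / ash / alder / maple / birch)
- the amount of Q, in percent of the Z charged of the flask you put first, at 20 h
- the amount of Q, in percent of the Z charged of the flask you put last, at 20 h

- the numbers in the tables scatter by 0.3 percentage points (one standard deviation)
- the earlier runs do not show what temperature does; that part of a forecast is a guess
- no earlier run changes the charge of G; that part of a forecast is a guess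

**The zero.** Average the last 3 readings of Z in north-east, 6.40 % of the charge, and multiply by that charge to get the ceiling concentration Zc, the free Z read beside Q in north-east at 40 °C, 0.0704 M; the field calls it the equilibrium monomer concentration, and a flask resting there is under thermodynamic control. Count a charge c of Z at 40 °C from Zc as the zero of the scale, assuming that Zc stays the same when c changes, so that the share of Z that ends as Q is (c − Zc)/c.

**The ladder.** Take the early rung first: treat the excess of Z above Zc in north-east as decaying exponentially, and its fall to 19.0 % of the charge at 1.50 h gives a relaxation time τ read as 0.748 h. On the next rung, at 4.00 h, which is longer than τ, north-east already stands on its plateau. On the last rung shown, up to 12.0 h, Z in north-east shifts by 0.4 percentage points against a scatter of 0.3 points.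

**My reckoning.** Assume that cedar and birch, with the G and temperature of north-east, climb as it did; then both have reached the ceiling well before 20 h, cedar at 93.0 % of Q and birch at 97.7 %. Leave ash, maple and alder unranked, since Zc and τ were read at one temperature and one charge of G.

**The forecast.** It gives ash > birch > maple > cedar > alder at 20 h, with 98 % of Q in its first flask and 10 % in its last, and birch > cedar > ash > maple > alder at 4.0 h, and it says “The temperature effects are guesses”. It ranks ash above birch, where my reckoning gives no rank for ash.

**The flasks.** The simulation gives birch > cedar > ash > alder > maple at 20 h, with 97.8 % of Q in the first flask and 43.8 % in the last, and birch > cedar > alder > ash > maple at 4.0 h.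

    Q + J → Z + J, rate k1*[J] as long as [Q] is above zero (k = 5.25 h⁻¹, Ea = 87.0 kJ mol⁻¹)
    Z + G → J + Q (k = 6.95 L mol⁻¹ h⁻¹, Ea = 64.0 kJ mol⁻¹)
    Z + J → Q + J, rate k3*[J]*[Z] (k = 79.0 L mol⁻¹ h⁻¹, Ea = 72.0 kJ mol⁻¹)
    2 G ⇌ E (K = 2200 L mol⁻¹, k = 12.6 L mol⁻¹ h⁻¹, Ea = 55.0 kJ mol⁻¹, ΔH = −30.0 kJ mol⁻¹)
    (constants at 40 °C)

**The neighbour.** Cedar ends at 93.4 % of Q and birch at 97.8 %, each near its reckoned ceiling. Now carry Zc to the neighbour flask, which is birch with 0.75 M of Z and all else kept: (c − Zc)/c gives 90.6 % of Q, leaving 9.39 % of its Z free. That flask reads 91.1 % of Q at 20.0 h, with 8.9 % of its Z free.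

The earlier runs and the new flask stem from a simulated flask on assumed constants; the scatter is artificial.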